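**Retrosynthetic overview**
- The target is disconnected at the primary allylic C–O bond: it comes from wighteone (6-prenylgenistein) by a late-stage, (E)-selective allylic C–H hydroxylation of the prenyl terminus (key step, new selenium catalyst).
- Wighteone comes from a 6-iodo-7,4'-bis-O-silyl genistein and a prenylstannane by Stille coupling, with the silyl ethers removed in the same pot.
- The 6-iodide comes from 7,4'-bis-O-silyl genistein (iodination directed by the chelated 5-OH), which comes from genistein.
- Rings: none is built. Rings A, B and C are bought intact in genistein, so no order of ring formation arises.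

Assumption: the target has no stereocentre, so "single enantiomer" is read as the single (E)-alkene isomer shown; that geometry is the only stereo-element the route has to set.

**Step 1**
Reactants: 1 genistein (5,7-dihydroxy-3-(4-hydroxyphenyl)-4H-chromen-4-one); 2 tert-butyldimethylsilyl chloride
Product: 3 7,4'-bis-O-(tert-butyldimethylsilyl)genistein (5-OH free)
Conditions: TBSCl (2.2 equiv), imidazole (4.5 equiv), DMF, 0 °C to rt
Reagents that add atoms: tert-butyldimethylsilyl chloride, CC(C)(C)[Si](C)(C)Cl
Why: Imidazole-promoted O-silylation (substitution at silicon): the acidic 7-OH and the 4'-OH react, whereas the 5-OH is held in a strong hydrogen bond to the C4 carbonyl and stays free with 2.2 equiv of silyl chloride at room temperature; no stereocentre is formed.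

**Step 2**
Reactants: 3 7,4'-bis-O-(tert-butyldimethylsilyl)genistein; 4 N-iodosuccinimide
Product: 5 6-iodo-7,4'-bis-O-(tert-butyldimethylsilyl)genistein
Conditions: NIS (1.05 equiv), DMF, rt, dark
Reagents that add atoms: N-iodosuccinimide, O=C1CCC(=O)N1I
Why: Electrophilic aromatic iodination (SEAr): ring A is the most electron-rich ring and the free, carbonyl-chelated 5-OH directs iodine to its only open ortho position, C6, the usual site for 5-hydroxy-7-alkoxychromen-4-ones, while the silyl ethers survive these neutral conditions; no stereocentre is formed.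

**Step 3**
Reactants: 5 6-iodo-7,4'-bis-O-(tert-butyldimethylsilyl)genistein; 6 tributyl(3-methylbut-2-en-1-yl)stannane
Product: 8 wighteone (5,7-dihydroxy-3-(4-hydroxyphenyl)-6-(3-methylbut-2-en-1-yl)-4H-chromen-4-one), via bis-silyl wighteone 7 (not isolated)
Conditions: Pd(PPh3)4 (5 mol%), DMF, 95 °C, Ar; then KHF2 (4 equiv), MeOH, rt, same pot
Reagents that add atoms: tributyl(3-methylbut-2-en-1-yl)stannane, CCCC[Sn](CCCC)(CCCC)CC=C(C)C
Why: Stille cross-coupling: zerovalent palladium inserts into the C6–I bond, the prenyl group is transferred from tin and reductive elimination at the unsubstituted allyl terminus gives the linear 3-methylbut-2-enyl group (the free chelated 5-OH is tolerated), after which bifluoride cleaves both aryl silyl ethers and precipitates the tin as Bu3SnF; no stereocentre is formed.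

**Step 4**
Reactants: 8 wighteone; 9 tert-butyl hydroperoxide
Product: 10 5,7-dihydroxy-6-[(2E)-4-hydroxy-3-methylbut-2-en-1-yl]-3-(4-hydroxyphenyl)-4H-chromen-4-one (target)
Conditions: SeO2 (5 mol%), pinacol (6 mol%), 4 Å molecular sieves, tBuOOH (1.5 equiv, 5.5 M in decane), EtOAc, 0 °C to rt
Reagents that add atoms: tert-butyl hydroperoxide, CC(C)(C)OO
Why: Proposed new method: a neutral, chelated tetravalent selenium ester catalyst, pinacol selenite (4,4,5,5-tetramethyl-1,3,2-dioxaselenolane 2-oxide, C6H12O3Se, CC1(C)O[Se](=O)OC1(C)C, formed in the flask from SeO2 and pinacol over sieves), is turned over by tBuOOH on a fully unprotected ortho-prenyl polyphenol; its Se=O unit should undergo an ene reaction with the electron-rich trisubstituted alkene (selenium bonds to the CH carbon and hydrogen is taken from a terminal methyl, not from the benzylic CH2, because that would require selenium at the fully substituted carbon), the allylic seleninate ester then undergoes a [2,3]-sigmatropic shift through an envelope transition state with the ArCH2 group pseudo-equatorial, which places oxygen on the terminal carbon and fixes the (E)-geometry, and the pendant tertiary hydroxyl of the ring-opened pinacol arm expels the product alcohol by intramolecular transesterification to give a cyclic divalent selenium diolate that tBuOOH reoxidises; the chelating diol, which has no carbinol C–H to oxidise, keeps selenium non-acidic (no chroman formation from the 5-OH or 7-OH onto the prenyl group), hinders phenol ligation and limits over-oxidation to the enal; closest known reaction type: Riley allylic oxidation in its catalytic SeO2/tBuOOH (Sharpless) form.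

**Compound list**
1 | genistein (5,7-dihydroxy-3-(4-hydroxyphenyl)-4H-chromen-4-one) | Oc1ccc(cc1)-c1coc2cc(O)cc(O)c2c1=O | starting material
2 | tert-butyldimethylsilyl chloride | CC(C)(C)[Si](C)(C)Cl | starting material
3 | 7-[(tert-butyldimethylsilyl)oxy]-3-{4-[(tert-butyldimethylsilyl)oxy]phenyl}-5-hydroxy-4H-chromen-4-one | CC(C)(C)[Si](C)(C)Oc1ccc(cc1)-c1coc2cc(O[Si](C)(C)C(C)(C)C)cc(O)c2c1=O | intermediate
4 | N-iodosuccinimide | O=C1CCC(=O)N1I | starting material
5 | 7-[(tert-butyldimethylsilyl)oxy]-3-{4-[(tert-butyldimethylsilyl)oxy]phenyl}-5-hydroxy-6-iodo-4H-chromen-4-one | CC(C)(C)[Si](C)(C)Oc1ccc(cc1)-c1coc2cc(O[Si](C)(C)C(C)(C)C)c(I)c(O)c2c1=O | intermediate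
6 | tributyl(3-methylbut-2-en-1-yl)stannane | CCCC[Sn](CCCC)(CCCC)CC=C(C)C | starting material
7 | 7-[(tert-butyldimethylsilyl)oxy]-3-{4-[(tert-butyldimethylsilyl)oxy]phenyl}-5-hydroxy-6-(3-methylbut-2-en-1-yl)-4H-chromen-4-one (bis-silyl wighteone) | CC(C)=CCc1c(O[Si](C)(C)C(C)(C)C)cc2occ(-c3ccc(O[Si](C)(C)C(C)(C)C)cc3)c(=O)c2c1O | intermediate
8 | wighteone (5,7-dihydroxy-3-(4-hydroxyphenyl)-6-(3-methylbut-2-en-1-yl)-4H-chromen-4-one) | CC(C)=CCc1c(O)cc2occ(-c3ccc(O)cc3)c(=O)c2c1O | intermediate
9 | tert-butyl hydroperoxide | CC(C)(C)OO | starting material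
10 | 5,7-dihydroxy-6-[(2E)-4-hydroxy-3-methylbut-2-en-1-yl]-3-(4-hydroxyphenyl)-4H-chromen-4-one | C/C(=C\Cc1c(O)cc2occ(-c3ccc(O)cc3)c(=O)c2c1O)CO | target

**Step count and risks**
Total step count: 4. Longest linear sequence: 4 steps (1 → 3 → 5 → 8 → 10).

The three steps most likely to fail:

Step 4, the proposed new hydroxylation. The catalyst is untested, so turnover may stall, phenols may still bind selenium, or some enal or chroman may form. The fallback uses known chemistry and sets out from 8. Acetylation (Ac2O, pyridine, DMAP, rt) gives wighteone triacetate F1. Classical Riley oxidation in its SeO2 (0.5 equiv)/tBuOOH form (CH2Cl2, rt), which is well precedented for acetylated prenylarenes and is (E)-selective by the same ene/[2,3] pathway, gives the (E)-allylic alcohol triacetate F2; any enal is reduced back with NaBH4/CeCl3·7H2O. K2CO3 in MeOH at rt then removes the three aryl acetates, and the fallback comes back to the route at 10.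

Step 3, the prenyl Stille coupling. Prenyl transfer can give some reverse-prenyl (1,1-dimethylallyl) isomer, and C6 is flanked by two oxygen substituents. The fallback sets out from 5 and builds the trisubstituted alkene by metathesis instead of transferring an intact prenyl group. Stille coupling with allyltributylstannane (Pd(PPh3)4, DMF, 90 °C), which has no regiochemical ambiguity, gives 6-allyl-7,4'-bis-O-(tert-butyldimethylsilyl)genistein F3. Cross-metathesis with excess 2-methylbut-2-ene (second-generation Grubbs catalyst, RuCl2(=CHPh)(H2IMes)(PCy3), CH2Cl2, 40 °C) converts allyl into prenyl, so the fallback comes back to the route at 7, which is desilylated with KHF2 in MeOH to 8 as in step 3.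

Step 2, the iodination. Iodine may go partly to C8 or twice into ring A, or a silyl ether may be lost. The fallback sets out from 3 and fixes the C6 position by connectivity instead of by directing effects. Mitsunobu etherification of the chelated 5-OH (allyl alcohol, PPh3, DIAD, THF, 0 °C to rt) gives 5-O-allyl-7,4'-bis-O-(tert-butyldimethylsilyl)genistein F4. Thermal aromatic Claisen rearrangement (N,N-diethylaniline, 190 °C) moves the allyl group to C6, the only free ortho position of O5, and gives 6-allyl-7,4'-bis-O-(tert-butyldimethylsilyl)genistein F3. Cross-metathesis with 2-methylbut-2-ene as above brings the fallback back to the route at 7, and KHF2 in MeOH then gives 8.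

**Further compounds**
F1 | step 4 | wighteone triacetate (5,7-diacetoxy-3-(4-acetoxyphenyl)-6-(3-methylbut-2-en-1-yl)-4H-chromen-4-one) | CC(C)=CCc1c(OC(C)=O)cc2occ(-c3ccc(OC(C)=O)cc3)c(=O)c2c1OC(C)=O
F2 | step 4 | 5,7-diacetoxy-3-(4-acetoxyphenyl)-6-[(2E)-4-hydroxy-3-methylbut-2-en-1-yl]-4H-chromen-4-one | C/C(=C\Cc1c(OC(C)=O)cc2occ(-c3ccc(OC(C)=O)cc3)c(=O)c2c1OC(C)=O)CO
F3 | step 3 | 6-allyl-7-[(tert-butyldimethylsilyl)oxy]-3-{4-[(tert-butyldimethylsilyl)oxy]phenyl}-5-hydroxy-4H-chromen-4-one | C=CCc1c(O[Si](C)(C)C(C)(C)C)cc2occ(-c3ccc(O[Si](C)(C)C(C)(C)C)cc3)c(=O)c2c1O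
F4 | step 2 | 5-(allyloxy)-7-[(tert-butyldimethylsilyl)oxy]-3-{4-[(tert-butyldimethylsilyl)oxy]phenyl}-4H-chromen-4-one | C=CCOc1cc(O[Si](C)(C)C(C)(C)C)cc2occ(-c3ccc(O[Si](C)(C)C(C)(C)C)cc3)c(=O)c12
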